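Diplotrin A is a 3-methoxyflavone, and the plan rests on cutting ring C at three bonds: C4a–C4, C4–C3 and O1–C2. The feature exploited is that C4 is a lone carbonyl carbon flanked by ring A (C4a) and C3, so it can enter as carbon monoxide between an ortho-iodophenol (ring A, with O1 already in place) and a terminal arylacetylene carrying ring B. One palladium-catalysed carbonylative annulation therefore assembles the whole pyranone. The precursors are 6-iodo-2,3-dimethoxyphenol and a 2,5-dibenzyloxy-4-methoxyphenylacetylene; the benzyl ethers keep the two ring B phenols distinct from the methyl ethers until a final hydrogenolysis, after C3 has been oxygenated and methylated.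

Key step: step 7

Remarks on the chemistry: flavone numbering is used throughout (O1, C2, C3, C4, C4a, C5–C8, C8a; ring B positions primed). Dimethyldioxirane is assumed to be used as a freshly prepared, titrated acetone solution (from KHSO5, NaHCO3 and acetone). All other reagents are taken as commercial.

Step 1
Reactants: 1 2,3-dimethoxyphenol
Product: 2 1,2-dimethoxy-3-(methoxymethoxy)benzene
Conditions: NaH, DMF, 0 °C; MOMCl, 0 °C to rt
Reagents that add atoms: chloromethyl methyl ether, COCCl
Why: Williamson-type O-alkylation of the sodium phenoxide with the reactive α-chloro ether should install the MOM acetal, which serves both as a base-stable protecting group and as the directing group for the next step.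

Step 2
Reactants: 2 1,2-dimethoxy-3-(methoxymethoxy)benzene
Product: 4 1-iodo-3,4-dimethoxy-2-(methoxymethoxy)benzene, via aryllithium 3 (not isolated)
Conditions: n-BuLi, TMEDA, THF, 0 °C; I2, −78 °C to rt
Reagents that add atoms: iodine, II
Why: Directed ortho-metalation, in which the MOM acetal chelates lithium far better than a methoxy group and has a single free ortho position, should place lithium next to the protected phenol oxygen, and iodine then converts the aryllithium into the aryl iodide.

Step 3
Reactants: 4 1-iodo-3,4-dimethoxy-2-(methoxymethoxy)benzene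
Product: 5 6-iodo-2,3-dimethoxyphenol
Conditions: HCl (cat.), MeOH, 50 °C
Reagents that add atoms: none
Why: Acid-catalysed acetal exchange with methanol (MOM ether cleavage) should free the phenol, while the aryl methyl ethers and the aryl iodide are inert to dilute methanolic HCl.

Step 4
Reactants: 6 methoxyhydroquinone (2-methoxybenzene-1,4-diol); 7 benzyl bromide
Product: 8 1,4-bis(benzyloxy)-2-methoxybenzene
Conditions: K2CO3, DMF, 60 °C, under N2
Reagents that add atoms: benzyl bromide (7), BrCc1ccccc1
Why: Double Williamson ether synthesis of both phenols with benzyl bromide and carbonate should proceed cleanly, provided air is excluded so that the hydroquinone dianion is not oxidised to the quinone.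

Step 5
Reactants: 8 1,4-bis(benzyloxy)-2-methoxybenzene
Product: 10 2,5-bis(benzyloxy)-4-methoxybenzaldehyde, via iminium salt 9 (not isolated)
Conditions: POCl3, DMF, 0 to 60 °C; aq NaOAc, rt
Reagents that add atoms: N,N-dimethylformamide, CN(C)C=O; water, O
Why: Vilsmeier–Haack formylation should occur at C5 of 8, the only open position that is para to one alkoxy group (the methoxy) and ortho to another without being flanked on both sides, and aryl benzyl ethers tolerate the chloroiminium reagent.

Step 6
Reactants: 10 2,5-bis(benzyloxy)-4-methoxybenzaldehyde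
Product: 12 1,4-bis(benzyloxy)-2-ethynyl-5-methoxybenzene, via diazoalkene 11 (not isolated)
Conditions: dimethyl (1-diazo-2-oxopropyl)phosphonate, K2CO3, MeOH/THF, 0 °C to rt
Reagents that add atoms: dimethyl (1-diazo-2-oxopropyl)phosphonate, COP(=O)(OC)C(=[N+]=[N-])C(C)=O
Why: Seyferth–Gilbert homologation in its Ohira–Bestmann form, in which methanolysis releases the diazomethylphosphonate anion, Horner–Wadsworth–Emmons-type olefination gives diazoalkene 11, and loss of N2 with a 1,2-hydride shift should deliver the terminal alkyne under mild base that leaves the benzyl ethers untouched.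

Step 7
Reactants: 5 6-iodo-2,3-dimethoxyphenol; 12 1,4-bis(benzyloxy)-2-ethynyl-5-methoxybenzene; 13 carbon monoxide
Product: 16 2-[2,5-bis(benzyloxy)-4-methoxyphenyl]-7,8-dimethoxy-4H-chromen-4-one, via hydroxyaryl ynone 14 (not isolated), via enaminone 15 (not isolated)
Conditions: PdCl2(PPh3)2 (5 mol %), CO (10 bar), Et2NH/DMF, 100 °C, pressure vessel, no copper salt
Reagents that add atoms: carbon monoxide (13), [C-]#[O+]
Why: Divalent palladium from PdCl2(PPh3)2 is reduced in the amine/CO medium to zerovalent palladium, which inserts into the C–I bond of 5; CO insertion gives an aroylpalladium iodide, and coupling with the amine-deprotonated alkyne 12 followed by reductive elimination forms C4a–C4 and C4–C3 in ynone 14. Diethylamine then adds to the alkyne carbon remote from the carbonyl to give enaminone 15, and the neighbouring phenol attacks this same carbon and expels the amine, forming O1–C2. The closest known reaction type is the palladium-catalysed carbonylative Sonogashira annulation of 2-iodophenols with terminal alkynes to flavones. Ring C closes in a 6-endo mode (6-endo-trig addition–elimination on 15, equivalent to 6-endo-dig attack on 14), and no stereocentre is created. Two selectivities are needed: CO insertion must outrun direct alkynylation of the arylpalladium species (which would end in a 2-arylbenzofuran), and six-membered closure must beat 5-exo closure to the aurone; CO pressure without copper favours the first, and the enaminone favours the second because its amine-bearing carbon is the only electrophilic site left for the phenol. In the substrates the iodide sits ortho to the one free phenol, the alkyne is terminal, and the 2'-oxygen of ring B is masked as a benzyl ether, so only the ring A oxygen can close onto C2 and the other methyl and benzyl ethers are spectators.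

Step 8
Reactants: 16 2-[2,5-bis(benzyloxy)-4-methoxyphenyl]-7,8-dimethoxy-4H-chromen-4-one
Product: 18 2-[2,5-bis(benzyloxy)-4-methoxyphenyl]-3-hydroxy-7,8-dimethoxy-4H-chromen-4-one, via flavone epoxide 17 (not isolated)
Conditions: DMDO (acetone solution), CH2Cl2, 0 °C to rt; then p-TsOH·H2O (cat.), CH2Cl2, rt
Reagents that add atoms: dimethyldioxirane, CC1(C)OO1
Why: Dioxirane epoxidation of the enol-ether-like C2=C3 bond should give the racemic, necessarily cis-fused epoxide 17 under neutral conditions, and acid-catalysed opening at the oxygen- and aryl-stabilised C2 followed by loss of H3 isomerises it to the flavonol, which erases both transient stereocentres.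

Step 9
Reactants: 18 2-[2,5-bis(benzyloxy)-4-methoxyphenyl]-3-hydroxy-7,8-dimethoxy-4H-chromen-4-one
Product: 19 2-[2,5-bis(benzyloxy)-4-methoxyphenyl]-3,7,8-trimethoxy-4H-chromen-4-one
Conditions: MeI, K2CO3, acetone, reflux
Reagents that add atoms: iodomethane, CI
Why: Williamson O-methylation of the acidic 3-hydroxyl, the only free OH in the molecule, should be selective by default because both ring B phenols are still benzylated.

Step 10
Reactants: 19 2-[2,5-bis(benzyloxy)-4-methoxyphenyl]-3,7,8-trimethoxy-4H-chromen-4-one
Product: 20 diplotrin A, 2-(2,5-dihydroxy-4-methoxyphenyl)-3,7,8-trimethoxy-4H-chromen-4-one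
Conditions: H2 (1 atm), 10% Pd/C, EtOAc/MeOH, rt; filtration and concentration under N2
Reagents that add atoms: none
Why: Catalytic hydrogenolysis of the two aryl benzyl ethers should release the 2'- and 5'-phenols under neutral, reducing conditions that spare the methyl ethers and the tetrasubstituted, vinylogous-ester C2=C3 bond and keep the hydroquinone from oxidising.

Compound list
1 | 2,3-dimethoxyphenol | COc1cccc(O)c1OC | starting material
2 | 1,2-dimethoxy-3-(methoxymethoxy)benzene | COCOc1cccc(OC)c1OC | intermediate
3 | [3,4-dimethoxy-2-(methoxymethoxy)phenyl]lithium (aryllithium, not isolated) | [Li]c1ccc(OC)c(OC)c1OCOC | intermediate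
4 | 1-iodo-3,4-dimethoxy-2-(methoxymethoxy)benzene | COCOc1c(I)ccc(OC)c1OC | intermediate
5 | 6-iodo-2,3-dimethoxyphenol | COc1ccc(I)c(O)c1OC | intermediate
6 | methoxyhydroquinone (2-methoxybenzene-1,4-diol) | COc1cc(O)ccc1O | starting material
7 | benzyl bromide | BrCc1ccccc1 | starting material
8 | 1,4-bis(benzyloxy)-2-methoxybenzene | COc1cc(OCc2ccccc2)ccc1OCc1ccccc1 | intermediate
9 | N-{[2,5-bis(benzyloxy)-4-methoxyphenyl]methylidene}-N-methylmethanaminium salt (iminium salt, counter-ion drawn as chloride, not isolated) | C[N+](C)=Cc1cc(OCc2ccccc2)c(OC)cc1OCc1ccccc1.[Cl-] | intermediate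
10 | 2,5-bis(benzyloxy)-4-methoxybenzaldehyde | COc1cc(OCc2ccccc2)c(C=O)cc1OCc1ccccc1 | intermediate
11 | 1,4-bis(benzyloxy)-2-(2-diazoethenyl)-5-methoxybenzene (diazoalkene, not isolated) | COc1cc(OCc2ccccc2)c(C=C=[N+]=[N-])cc1OCc1ccccc1 | intermediate
12 | 1,4-bis(benzyloxy)-2-ethynyl-5-methoxybenzene | C#Cc1cc(OCc2ccccc2)c(OC)cc1OCc1ccccc1 | intermediate
13 | carbon monoxide | [C-]#[O+] | starting material
14 | 3-[2,5-bis(benzyloxy)-4-methoxyphenyl]-1-(2-hydroxy-3,4-dimethoxyphenyl)prop-2-yn-1-one (hydroxyaryl ynone, not isolated) | COc1ccc(C(=O)C#Cc2cc(OCc3ccccc3)c(OC)cc2OCc2ccccc2)c(O)c1OC | intermediate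
15 | 3-[2,5-bis(benzyloxy)-4-methoxyphenyl]-3-(diethylamino)-1-(2-hydroxy-3,4-dimethoxyphenyl)prop-2-en-1-one (enaminone, not isolated; double-bond geometry not fixed, E and Z interconvert) | CCN(CC)C(=CC(=O)c1ccc(OC)c(OC)c1O)c1cc(OCc2ccccc2)c(OC)cc1OCc1ccccc1 | intermediate
16 | 2-[2,5-bis(benzyloxy)-4-methoxyphenyl]-7,8-dimethoxy-4H-chromen-4-one | COc1cc(OCc2ccccc2)c(-c2cc(=O)c3ccc(OC)c(OC)c3o2)cc1OCc1ccccc1 | intermediate
17 | 1a-[2,5-bis(benzyloxy)-4-methoxyphenyl]-3,4-dimethoxy-1a,7a-dihydro-7H-oxireno[2,3-b]chromen-7-one (flavone 2,3-epoxide, racemic, cis-fused, one enantiomer drawn, not isolated) | COc1cc(OCc2ccccc2)c([C@]23O[C@H]2C(=O)c2ccc(OC)c(OC)c2O3)cc1OCc1ccccc1 | intermediate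
18 | 2-[2,5-bis(benzyloxy)-4-methoxyphenyl]-3-hydroxy-7,8-dimethoxy-4H-chromen-4-one | COc1cc(OCc2ccccc2)c(-c2oc3c(OC)c(OC)ccc3c(=O)c2O)cc1OCc1ccccc1 | intermediate
19 | 2-[2,5-bis(benzyloxy)-4-methoxyphenyl]-3,7,8-trimethoxy-4H-chromen-4-one | COc1cc(OCc2ccccc2)c(-c2oc3c(OC)c(OC)ccc3c(=O)c2OC)cc1OCc1ccccc1 | intermediate
20 | diplotrin A, 2-(2,5-dihydroxy-4-methoxyphenyl)-3,7,8-trimethoxy-4H-chromen-4-one (achiral) | COc1cc(O)c(-c2oc3c(OC)c(OC)ccc3c(=O)c2OC)cc1O | target

Total step count: 10 (steps 1–3 make the ring A partner, steps 4–6 the ring B partner, steps 7–10 are common).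
Longest linear sequence: 7 steps (steps 4, 5, 6, 7, 8, 9, 10 from methoxyhydroquinone; the ring A branch, steps 1, 2, 3, 7, 8, 9, 10, is equally long).

Steps most likely to fail

Step 7. The arylpalladium species may couple with the alkyne before CO is inserted and then cyclise to a benzofuran. The ynone may also close in the 5-exo sense, or oxidative addition into the electron-rich, doubly ortho-oxygenated C–I bond may be slow enough for the alkyne to oligomerise at 100 °C. The fallback sets out from MOM ether 2 and alkyne 12 and comes back at flavone 16, taking the C4 carbon from DMF instead of CO and using no palladium. Aryllithium 3, made as in step 2, is quenched with DMF instead of iodine to give 3,4-dimethoxy-2-(methoxymethoxy)benzaldehyde F1. Alkyne 12 is deprotonated with n-BuLi (THF, −78 °C) to {[2,5-bis(benzyloxy)-4-methoxyphenyl]ethynyl}lithium F2, which adds to F1 to give racemic 3-[2,5-bis(benzyloxy)-4-methoxyphenyl]-1-[3,4-dimethoxy-2-(methoxymethoxy)phenyl]prop-2-yn-1-ol F3. Oxidation with MnO2 (CH2Cl2, rt) should give 3-[2,5-bis(benzyloxy)-4-methoxyphenyl]-1-[3,4-dimethoxy-2-(methoxymethoxy)phenyl]prop-2-yn-1-one F4. Methanolic HCl then removes the MOM group to release hydroxyaryl ynone 14, and warming with Et2NH in EtOH should carry it through enaminone 15 to 16 by the same 6-endo addition–elimination.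

Step 8. Epoxidation of the C2=C3 bond is slow, so oxidation at the benzylic C–H bonds of the benzyl ethers or on the electron-rich ring B may compete, and the epoxide may open along other paths than enolisation. The fallback sets out from flavone 16 and comes back at flavonol 18 without an electrophilic oxidant acting on the intact molecule. Deprotonation at C3 with LDA (THF, −78 °C) gives {2-[2,5-bis(benzyloxy)-4-methoxyphenyl]-7,8-dimethoxy-4-oxo-4H-chromen-3-yl}lithium F5. Trapping with B(OMe)3 and a mildly acidic aqueous work-up gives {2-[2,5-bis(benzyloxy)-4-methoxyphenyl]-7,8-dimethoxy-4-oxo-4H-chromen-3-yl}boronic acid F6, and oxidation of the C–B bond with H2O2/AcOH should give 18.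

Step 2. Part of the metalation may occur next to the C3 methoxy group instead of next to the MOM ether, or lithiation may stay incomplete, and a regioisomeric iodide would then be carried into the key step. The fallback sets out from phenol 1 and comes back at iodophenol 5, replacing the acetal director by the strongest oxygen-based one. Carbamoylation of 1 (NaH, THF; ClCONEt2) gives 2,3-dimethoxyphenyl N,N-diethylcarbamate F7. Metalation with s-BuLi/TMEDA (THF, −78 °C) gives [2-(diethylcarbamoyloxy)-3,4-dimethoxyphenyl]lithium F8, which is quenched with I2 at −78 °C, before any anionic Fries shift, to give 6-iodo-2,3-dimethoxyphenyl N,N-diethylcarbamate F9. Hydrolysis (NaOH, EtOH/H2O, reflux) should release 5.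

Further compounds
F1 | step 7 | 3,4-dimethoxy-2-(methoxymethoxy)benzaldehyde | COCOc1c(C=O)ccc(OC)c1OC
F2 | step 7 | {[2,5-bis(benzyloxy)-4-methoxyphenyl]ethynyl}lithium | [Li]C#Cc1cc(OCc2ccccc2)c(OC)cc1OCc1ccccc1
F3 | step 7 | 3-[2,5-bis(benzyloxy)-4-methoxyphenyl]-1-[3,4-dimethoxy-2-(methoxymethoxy)phenyl]prop-2-yn-1-ol (racemic) | COCOc1c(C(O)C#Cc2cc(OCc3ccccc3)c(OC)cc2OCc2ccccc2)ccc(OC)c1OC
F4 | step 7 | 3-[2,5-bis(benzyloxy)-4-methoxyphenyl]-1-[3,4-dimethoxy-2-(methoxymethoxy)phenyl]prop-2-yn-1-one | COCOc1c(C(=O)C#Cc2cc(OCc3ccccc3)c(OC)cc2OCc2ccccc2)ccc(OC)c1OC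
F5 | step 8 | {2-[2,5-bis(benzyloxy)-4-methoxyphenyl]-7,8-dimethoxy-4-oxo-4H-chromen-3-yl}lithium | COc1cc(OCc2ccccc2)c(-c2oc3c(OC)c(OC)ccc3c(=O)c2[Li])cc1OCc1ccccc1
F6 | step 8 | {2-[2,5-bis(benzyloxy)-4-methoxyphenyl]-7,8-dimethoxy-4-oxo-4H-chromen-3-yl}boronic acid | COc1cc(OCc2ccccc2)c(-c2oc3c(OC)c(OC)ccc3c(=O)c2B(O)O)cc1OCc1ccccc1
F7 | step 2 | 2,3-dimethoxyphenyl N,N-diethylcarbamate | CCN(CC)C(=O)Oc1cccc(OC)c1OC
F8 | step 2 | [2-(diethylcarbamoyloxy)-3,4-dimethoxyphenyl]lithium | CCN(CC)C(=O)Oc1c([Li])ccc(OC)c1OC
F9 | step 2 | 6-iodo-2,3-dimethoxyphenyl N,N-diethylcarbamate | CCN(CC)C(=O)Oc1c(I)ccc(OC)c1OC
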